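**Plan**

- Retrosynthesis: the pyran ring is opened at O1–C8a and C2–C3, with formaldehyde placed between C3 of an α-aryl ketone and a fluorine-bearing C8a. The C3–C1' bond (ketone α-arylation), the C4–C4a bond (aryllithium acylation) and the two aryl–prenyl bonds (lithiation between two oxygens) are cut next.
- Forward: a ring A acetophenone (from 5-fluororesorcinol) and a ring B bromide (from resorcinol) are joined to a deoxybenzoin. Formaldehyde then closes the pyran ring in one flask to an isoflavanone; reduction with deoxygenation and MOM removal finish the route.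
- Enabling feature: C4 is benzylic to the phloroglucinol-type ring A. Carried as a ketone it acidifies C3–H (together with ring B) and activates the ortho carbon C8a for fluoride displacement, while the oxygens on C5 and C7 are meta to C8a. The oxygens on C5, C7 and C8a later stabilize a C4 cation, so the ketone can be taken out again.
- Stereochemistry: C3 is set by Ru-catalysed asymmetric transfer hydrogenation with dynamic kinetic resolution of the racemizing isoflavanone (cis-(3R,4R) alcohol). The C4 center is erased by deoxygenation, leaving (3R).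

Key step: step 10

Remark: the three phenols that end free are carried as methoxymethyl (MOM) ethers; "prenyl" means 3-methylbut-2-en-1-yl; atom numbers (O1, C2 … C8a, C1' …) are those of the 3-arylchroman skeleton; both starting phenols are taken as catalogue compounds.

**Route**

Step 1
Reactants: 1 5-fluororesorcinol
Product: 2 1-fluoro-3,5-bis(methoxymethoxy)benzene
Conditions: NaH, MOMCl, DMF, 0 °C → rt
Reagents that add atoms: chloromethyl methyl ether (MOMCl), COCCl
Why: Williamson-type O-alkylation of both phenoxides should give the bis-MOM ether, whose acetal oxygens later direct lithiation.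

Step 2
Reactants: 2 1-fluoro-3,5-bis(methoxymethoxy)benzene
Product: 4 5-fluoro-1,3-bis(methoxymethoxy)-2-(3-methylbut-2-en-1-yl)benzene, via aryllithium 3 (not isolated)
Conditions: n-BuLi, Et2O, 0 °C; then CuBr·SMe2 (10 mol %), prenyl bromide, −78 °C → rt
Reagents that add atoms: prenyl bromide (1-bromo-3-methylbut-2-ene), CC(C)=CCBr
Why: Directed ortho-metalation, in which n-BuLi held by both MOM groups should remove the proton between them rather than one next to fluorine (alkyllithiums without superbase additives follow the alkoxy groups), followed by copper-catalysed alkylation of aryllithium 3 with prenyl bromide to the linear prenyl arene.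

Step 3
Reactants: 4 5-fluoro-1,3-bis(methoxymethoxy)-2-(3-methylbut-2-en-1-yl)benzene
Product: 6 1-[6-fluoro-2,4-bis(methoxymethoxy)-3-(3-methylbut-2-en-1-yl)phenyl]ethan-1-one, via aryllithium 5 (not isolated)
Conditions: n-BuLi, THF, −78 °C; then MeC(O)N(OMe)Me, −78 °C; aq. NH4Cl
Reagents that add atoms: N-methoxy-N-methylacetamide, CC(=O)N(C)OC
Why: The two remaining ring positions are equivalent and each lies between F and OMOM, so ortho-lithiation at −78 °C (cold enough to prevent loss of LiF to an aryne) and Weinreb acylation should place the future C4 carbonyl on C4a without over-addition.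

Step 4
Reactants: 6 1-[6-fluoro-2,4-bis(methoxymethoxy)-3-(3-methylbut-2-en-1-yl)phenyl]ethan-1-one
Product: 7 1-[6-fluoro-2-hydroxy-4-(methoxymethoxy)-3-(3-methylbut-2-en-1-yl)phenyl]ethan-1-one
Conditions: HCl (cat.), MeOH, 0 °C → rt
Reagents that add atoms: none
Why: Acid-catalysed acetal exchange should remove only the MOM group ortho to the acetyl group, because that oxygen is activated by hydrogen bonding to the carbonyl and the freed phenol is held by the same hydrogen bond, a selectivity well known for ortho-acyl aryl MOM ethers, under conditions mild enough to spare the prenyl group.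

Step 5
Reactants: 7 1-[6-fluoro-2-hydroxy-4-(methoxymethoxy)-3-(3-methylbut-2-en-1-yl)phenyl]ethan-1-one
Product: 8 1-[6-fluoro-2-methoxy-4-(methoxymethoxy)-3-(3-methylbut-2-en-1-yl)phenyl]ethan-1-one
Conditions: MeI, K2CO3, acetone, reflux
Reagents that add atoms: iodomethane, CI
Why: Williamson O-methylation of the chelated phenol fixes the future C5 methoxy group while the future C7 oxygen stays as its MOM ether.

Step 6
Reactants: 9 resorcinol
Product: 10 1,3-bis(methoxymethoxy)benzene
Conditions: NaH, MOMCl, DMF, 0 °C → rt
Reagents that add atoms: chloromethyl methyl ether (MOMCl), COCCl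
Why: Williamson-type O-alkylation protects both phenols and provides the two directing groups for the lithiations of ring B.

Step 7
Reactants: 10 1,3-bis(methoxymethoxy)benzene
Product: 12 1,3-bis(methoxymethoxy)-2-(3-methylbut-2-en-1-yl)benzene, via aryllithium 11 (not isolated)
Conditions: n-BuLi, THF, 0 °C → rt; then CuBr·SMe2 (10 mol %), prenyl bromide, −78 °C → rt
Reagents that add atoms: prenyl bromide (1-bromo-3-methylbut-2-ene), CC(C)=CCBr
Why: Directed ortho-metalation at the position flanked by both MOM groups and copper-catalysed alkylation with prenyl bromide is the standard entry to 2-prenylresorcinol ethers.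

Step 8
Reactants: 12 1,3-bis(methoxymethoxy)-2-(3-methylbut-2-en-1-yl)benzene
Product: 14 1-bromo-2,4-bis(methoxymethoxy)-3-(3-methylbut-2-en-1-yl)benzene, via aryllithium 13 (not isolated)
Conditions: n-BuLi, TMEDA, Et2O, 0 °C; then BrCl2C–CCl2Br, −78 °C → rt
Reagents that add atoms: 1,2-dibromo-1,1,2,2-tetrachloroethane, ClC(Cl)(Br)C(Cl)(Cl)Br
Why: A second directed ortho-metalation next to one MOM group (the site between them is now occupied) and bromine transfer from the dibromide should give the aryl bromide without an electrophilic brominating agent that would attack the prenyl alkene.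

Step 9
Reactants: 8 1-[6-fluoro-2-methoxy-4-(methoxymethoxy)-3-(3-methylbut-2-en-1-yl)phenyl]ethan-1-one; 14 1-bromo-2,4-bis(methoxymethoxy)-3-(3-methylbut-2-en-1-yl)benzene
Product: 15 2-[2,4-bis(methoxymethoxy)-3-(3-methylbut-2-en-1-yl)phenyl]-1-[6-fluoro-2-methoxy-4-(methoxymethoxy)-3-(3-methylbut-2-en-1-yl)phenyl]ethan-1-one
Conditions: Pd(OAc)2 (2 mol %), P(t-Bu)3 (4 mol %), NaOtBu, toluene, 70 °C
Reagents that add atoms: none
Why: Palladium-catalysed α-arylation of a ketone enolate, in which zerovalent palladium inserts into the C–Br bond of 14, the sodium enolate of 8 binds and reductive elimination forms the C3–C1' bond, with the bulky phosphine favouring mono-arylation, the C–F bond inert and ring A shielded from SNAr while the ketone is enolized.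

Step 10
Reactants: 15 2-[2,4-bis(methoxymethoxy)-3-(3-methylbut-2-en-1-yl)phenyl]-1-[6-fluoro-2-methoxy-4-(methoxymethoxy)-3-(3-methylbut-2-en-1-yl)phenyl]ethan-1-one
Product: 17 rac-3-[2,4-bis(methoxymethoxy)-3-(3-methylbut-2-en-1-yl)phenyl]-5-methoxy-7-(methoxymethoxy)-6-(3-methylbut-2-en-1-yl)-2,3-dihydro-4H-chromen-4-one, via aldol 16 (not isolated)
Conditions: 37% aq. CH2O (1.2 equiv), K2CO3, DMSO, rt → 70 °C
Reagents that add atoms: formaldehyde, C=O
Why: Proposed new method: K2CO3 generates the enolate at C3, stabilized by the C4 ketone and ring B, which adds to formaldehyde to form C2–C3 (aldol 16); the C2 alkoxide then attacks C8a and expels fluoride through a Meisenheimer complex whose charge is taken up by the ortho C4 carbonyl, forming O1–C8a. The closest known reaction types are the base-mediated hydroxymethylation of deoxybenzoins with formaldehyde and the intramolecular SNAr of oxygen nucleophiles onto 2-fluoroaryl ketones that gives chromones and chromanones; their combination in one flask on a 2-fluorodeoxybenzoin is the new element. The pyran ring closes as a six-membered addition–elimination at an sp2 carbon, formally a 6-endo-trig conjugate addition to the C8a=C4a–C4=O unit followed by loss of fluoride. C3 becomes a stereocenter but is formed racemic and stays epimerizable next to the ketone, so no control is sought here and the configuration is fixed in step 11. The step needs O-attack at C8a to outrun E1cB dehydration of 16 and a second hydroxymethylation: water keeps enone and aldol in equilibrium, formaldehyde is held to a slight excess, only the fluoride displacement is irreversible, and the oxygens on C5 and C7 sit meta to C8a so that they do not oppose the Meisenheimer complex.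

Step 11
Reactants: 17 rac-3-[2,4-bis(methoxymethoxy)-3-(3-methylbut-2-en-1-yl)phenyl]-5-methoxy-7-(methoxymethoxy)-6-(3-methylbut-2-en-1-yl)-2,3-dihydro-4H-chromen-4-one
Product: 19 (3R)-3-[2,4-bis(methoxymethoxy)-3-(3-methylbut-2-en-1-yl)phenyl]-5-methoxy-7-(methoxymethoxy)-6-(3-methylbut-2-en-1-yl)-3,4-dihydro-2H-chromene, via cis-alcohol 18 (not isolated)
Conditions: RuCl(p-cymene)[(R,R)-TsDPEN] (5 mol %), HCO2H/Et3N (5:2), EtOAc, 40 °C
Reagents that add atoms: none
Why: Noyori–Ikariya asymmetric transfer hydrogenation with dynamic kinetic resolution, in which the α-aryl ketone racemizes through its enol under Et3N while the (R,R)-catalyst should reduce one enantiomer faster to the cis-(3R,4R) alcohol 18 (hydride delivered anti to the C3 aryl group, C4 configuration as expected from the usual aryl ketone model), which fixes C3, after which the C4 alcohol ionizes in the formic acid medium to a cation stabilized by the oxygens on C5, C7 and C8a and is reduced by the ruthenium hydride, a reduction–deoxygenation cascade precedented for 7-alkoxyisoflavanones that leaves C3 untouched.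

Step 12
Reactants: 19 (3R)-3-[2,4-bis(methoxymethoxy)-3-(3-methylbut-2-en-1-yl)phenyl]-5-methoxy-7-(methoxymethoxy)-6-(3-methylbut-2-en-1-yl)-3,4-dihydro-2H-chromene
Product: 20 licoricidin, 4-[(3R)-7-hydroxy-5-methoxy-6-(3-methylbut-2-en-1-yl)-3,4-dihydro-2H-chromen-3-yl]-2-(3-methylbut-2-en-1-yl)benzene-1,3-diol
Conditions: 3 M aq. HCl, MeOH, 40 °C
Reagents that add atoms: none
Why: Acid-catalysed methanolysis of the three aryl MOM acetals frees the phenols, with short exposure at moderate temperature chosen because ortho-prenyl phenols can cyclize to dimethylchromans under stronger acid, and C3 carries no acidic or ionizable group and keeps its configuration.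

**Compound list**

1 | 5-fluororesorcinol (5-fluorobenzene-1,3-diol) | Oc1cc(O)cc(F)c1 | starting material
2 | 1-fluoro-3,5-bis(methoxymethoxy)benzene | COCOc1cc(F)cc(OCOC)c1 | intermediate
3 | [4-fluoro-2,6-bis(methoxymethoxy)phenyl]lithium | [Li]c1c(OCOC)cc(F)cc1OCOC | intermediate
4 | 5-fluoro-1,3-bis(methoxymethoxy)-2-(3-methylbut-2-en-1-yl)benzene | COCOc1cc(F)cc(OCOC)c1CC=C(C)C | intermediate
5 | [6-fluoro-2,4-bis(methoxymethoxy)-3-(3-methylbut-2-en-1-yl)phenyl]lithium | [Li]c1c(F)cc(OCOC)c(CC=C(C)C)c1OCOC | intermediate
6 | 1-[6-fluoro-2,4-bis(methoxymethoxy)-3-(3-methylbut-2-en-1-yl)phenyl]ethan-1-one | CC(=O)c1c(F)cc(OCOC)c(CC=C(C)C)c1OCOC | intermediate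
7 | 1-[6-fluoro-2-hydroxy-4-(methoxymethoxy)-3-(3-methylbut-2-en-1-yl)phenyl]ethan-1-one | CC(=O)c1c(F)cc(OCOC)c(CC=C(C)C)c1O | intermediate
8 | 1-[6-fluoro-2-methoxy-4-(methoxymethoxy)-3-(3-methylbut-2-en-1-yl)phenyl]ethan-1-one | CC(=O)c1c(F)cc(OCOC)c(CC=C(C)C)c1OC | intermediate
9 | resorcinol (benzene-1,3-diol) | Oc1cccc(O)c1 | starting material
10 | 1,3-bis(methoxymethoxy)benzene | COCOc1cccc(OCOC)c1 | intermediate
11 | [2,6-bis(methoxymethoxy)phenyl]lithium | [Li]c1c(OCOC)cccc1OCOC | intermediate
12 | 1,3-bis(methoxymethoxy)-2-(3-methylbut-2-en-1-yl)benzene | COCOc1cccc(OCOC)c1CC=C(C)C | intermediate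
13 | [2,4-bis(methoxymethoxy)-3-(3-methylbut-2-en-1-yl)phenyl]lithium | [Li]c1ccc(OCOC)c(CC=C(C)C)c1OCOC | intermediate
14 | 1-bromo-2,4-bis(methoxymethoxy)-3-(3-methylbut-2-en-1-yl)benzene | Brc1ccc(OCOC)c(CC=C(C)C)c1OCOC | intermediate
15 | 2-[2,4-bis(methoxymethoxy)-3-(3-methylbut-2-en-1-yl)phenyl]-1-[6-fluoro-2-methoxy-4-(methoxymethoxy)-3-(3-methylbut-2-en-1-yl)phenyl]ethan-1-one | COc1c(CC=C(C)C)c(OCOC)cc(F)c1C(=O)Cc1ccc(OCOC)c(CC=C(C)C)c1OCOC | intermediate
16 | rac-2-[2,4-bis(methoxymethoxy)-3-(3-methylbut-2-en-1-yl)phenyl]-1-[6-fluoro-2-methoxy-4-(methoxymethoxy)-3-(3-methylbut-2-en-1-yl)phenyl]-3-hydroxypropan-1-one | COc1c(CC=C(C)C)c(OCOC)cc(F)c1C(=O)C(CO)c1ccc(OCOC)c(CC=C(C)C)c1OCOC | intermediate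
17 | rac-3-[2,4-bis(methoxymethoxy)-3-(3-methylbut-2-en-1-yl)phenyl]-5-methoxy-7-(methoxymethoxy)-6-(3-methylbut-2-en-1-yl)-2,3-dihydro-4H-chromen-4-one | COc1c(CC=C(C)C)c(OCOC)cc2c1C(=O)C(c1ccc(OCOC)c(CC=C(C)C)c1OCOC)CO2 | intermediate
18 | (3R,4R)-3-[2,4-bis(methoxymethoxy)-3-(3-methylbut-2-en-1-yl)phenyl]-5-methoxy-7-(methoxymethoxy)-6-(3-methylbut-2-en-1-yl)-3,4-dihydro-2H-chromen-4-ol (cis) | COc1c(CC=C(C)C)c(OCOC)cc2c1[C@H](O)[C@H](c1ccc(OCOC)c(CC=C(C)C)c1OCOC)CO2 | intermediate
19 | (3R)-3-[2,4-bis(methoxymethoxy)-3-(3-methylbut-2-en-1-yl)phenyl]-5-methoxy-7-(methoxymethoxy)-6-(3-methylbut-2-en-1-yl)-3,4-dihydro-2H-chromene | COc1c(CC=C(C)C)c(OCOC)cc2c1C[C@H](c1ccc(OCOC)c(CC=C(C)C)c1OCOC)CO2 | intermediate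
20 | licoricidin, 4-[(3R)-7-hydroxy-5-methoxy-6-(3-methylbut-2-en-1-yl)-3,4-dihydro-2H-chromen-3-yl]-2-(3-methylbut-2-en-1-yl)benzene-1,3-diol | COc1c(CC=C(C)C)c(O)cc2c1C[C@H](c1ccc(O)c(CC=C(C)C)c1O)CO2 | target

**Count and risks**

Total step count: 12. Longest linear sequence: 9 steps (steps 1–5, then 9–12).

Step 10 (proposed method). The aldol 16 may dehydrate by E1cB to a 2-arylacrylophenone that has lost its oxygen nucleophile, a second hydroxymethylation at C3 may occur, or fluoride displacement may be too slow at the temperature the aldol tolerates. The fallback uses known chemistry and forms the same two bonds. It sets out from 15: Claisen formylation with ethyl formate and NaH in THF should give the α-hydroxymethylene ketone F1. Heating F1 with K2CO3 in DMF lets the enolate oxygen displace fluoride, the established SNAr route from 2-fluoroaryl 1,3-dicarbonyl compounds to chromones, and should give the isoflavone F2. Conjugate reduction of F2 with LiBH(s-Bu)3 in THF at −78 °C returns to the route at 17.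

Step 11. Hydride transfer to the electron-rich ketone flanked by the C5 methoxy group may be slow. At the cation stage, loss of the C3 proton to an isoflav-3-ene and reprotonation may erode the enantiomeric purity. The fallback separates reduction from deoxygenation and avoids the cation. It sets out from 17: transfer hydrogenation with the same catalyst in HCO2H/Et3N (1:1) at rt, where the alcohol should not ionize, and isolation of 18. Treatment of 18 with 1,1'-thiocarbonyldiimidazole and DMAP in CH2Cl2 should give the imidazole-1-carbothioate F3. Barton–McCombie reduction of F3 with Bu3SnH and AIBN in toluene at 80 °C proceeds through a C4 radical that cannot touch C3 and comes back to the route at 19.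

Step 2. Deprotonation next to fluorine may compete with deprotonation between the two MOM groups, which would give a regioisomeric prenyl arene or aryne-derived decomposition. The fallback fixes the regiochemistry by electrophilic substitution and a Claisen rearrangement instead of by competing lithiation sites. It sets out from 1: Friedel–Crafts acetylation (AcOH, BF3·OEt2, 90 °C) ortho to one hydroxyl and para to the other should give 1-(2-fluoro-4,6-dihydroxyphenyl)ethan-1-one F4. Selective MOM protection of the non-chelated para hydroxyl (MOMCl, DIPEA, CH2Cl2) gives 1-[2-fluoro-6-hydroxy-4-(methoxymethoxy)phenyl]ethan-1-one F5. Tsuji–Trost O-alkylation with tert-butyl 2-methylbut-3-en-2-yl carbonate and Pd(PPh3)4 in THF gives the 1,1-dimethylallyl aryl ether F6. Aromatic Claisen rearrangement of F6 on heating in N,N-diethylaniline moves the allyl unit, with inversion to a linear prenyl group, to the only free ortho position and comes back to the route at 7.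

**Further compounds**

F1 | step 10 | 2-[2,4-bis(methoxymethoxy)-3-(3-methylbut-2-en-1-yl)phenyl]-1-[6-fluoro-2-methoxy-4-(methoxymethoxy)-3-(3-methylbut-2-en-1-yl)phenyl]-3-hydroxyprop-2-en-1-one (α-hydroxymethylene ketone) | COc1c(CC=C(C)C)c(OCOC)cc(F)c1C(=O)C(=CO)c1ccc(OCOC)c(CC=C(C)C)c1OCOC
F2 | step 10 | 3-[2,4-bis(methoxymethoxy)-3-(3-methylbut-2-en-1-yl)phenyl]-5-methoxy-7-(methoxymethoxy)-6-(3-methylbut-2-en-1-yl)-4H-chromen-4-one (isoflavone) | COc1c(CC=C(C)C)c(OCOC)cc2c1C(=O)C(c1ccc(OCOC)c(CC=C(C)C)c1OCOC)=CO2
F3 | step 11 | O-[(3R,4R)-3-[2,4-bis(methoxymethoxy)-3-(3-methylbut-2-en-1-yl)phenyl]-5-methoxy-7-(methoxymethoxy)-6-(3-methylbut-2-en-1-yl)-3,4-dihydro-2H-chromen-4-yl] 1H-imidazole-1-carbothioate | COc1c(CC=C(C)C)c(OCOC)cc2c1[C@H](OC(=S)n1ccnc1)[C@H](c1ccc(OCOC)c(CC=C(C)C)c1OCOC)CO2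
F4 | step 2 | 1-(2-fluoro-4,6-dihydroxyphenyl)ethan-1-one | CC(=O)c1c(O)cc(O)cc1F
F5 | step 2 | 1-[2-fluoro-6-hydroxy-4-(methoxymethoxy)phenyl]ethan-1-one | CC(=O)c1c(O)cc(OCOC)cc1F
F6 | step 2 | 1-[2-fluoro-4-(methoxymethoxy)-6-[(2-methylbut-3-en-2-yl)oxy]phenyl]ethan-1-one | CC(=O)c1c(OC(C)(C)C=C)cc(OCOC)cc1F
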